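Ring A is closed last on a complete ring B. The C4–C5 bond unites two carbons of like polarity: C4 is alpha to the C3 ketone, and C5 is the alpha carbon of the ring B enone from which the C6 carbinol derives (a 1,4-relationship of O3 and O6). C5 is therefore inverted to an acceptor as a vinyl bromide, and a palladium-catalysed intramolecular enolate alkenylation closes ring A. The product's C4–H, flanked by the ketone and the tetrasubstituted C5=C10 alkene, is deprotonated in the flask; the planar dienolate is hydroxymethylated anti to the C6 silyl ether, so quaternary C4 forms stereoconvergently. The precursor is a monocyclic 2-bromocyclohexenyl ethyl ketone.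

Key step: step 8

Remark on locants: ring A = C1, C2, C3 (ketone), C4 (bears methyl C18 and CH2O C19), C5, C10; ring B = C5, C6 (carbinol), C7, C8 (methyl), C9 (methyl and side chain C11–C12), C10; butenolide = C13–C16. The target is (4S,6S,8S,9R).
Remark: the route is written for the enantiomer of the TADDOL catalyst that induces the absolute sense drawn for 3; both enantiomers are commercially available.
Remark: C5 in 5, C10 in 11 and 12 and C4 in F1 are stereocentres of no consequence (all are destroyed later) and are left undefined.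

Step 1
Reactants: 1 (E)-2-methylbut-2-enal; 2 (E)-3-[(tert-butyldimethylsilyl)oxy]-N,N-dimethylbuta-1,3-dien-1-amine
Product: 4 (1S,5S,6R)-3-[(tert-butyldimethylsilyl)oxy]-6-ethenyl-N,N,5,6-tetramethylcyclohex-2-en-1-amine, via aldehyde cycloadduct 3 (not isolated)
Conditions: 1-naphthyl-TADDOL (20 mol%) of the appropriate hand, toluene, −40 °C; then Ph3P=CH2 (from Ph3PCH3Br and KN(SiMe3)2), THF, −78 → 0 °C
Reagents that add atoms: methylenetriphenylphosphorane, C=P(c1ccccc1)(c1ccccc1)c1ccccc1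
Why: The hydrogen-bond-catalysed Diels–Alder reaction of the 1-amino-3-siloxydiene with the E-enal should be endo- and regioselective, so the dienophile geometry fixes the cis relation of the C8 and C9 methyl groups and the catalyst the absolute sense, and the non-enolisable neopentyl aldehyde is then methylenated in the same flask by a Wittig reaction.

Step 2
Reactants: 4 (1S,5S,6R)-3-[(tert-butyldimethylsilyl)oxy]-6-ethenyl-N,N,5,6-tetramethylcyclohex-2-en-1-amine
Product: 6 (4R,5S)-2-bromo-4-ethenyl-4,5-dimethylcyclohex-2-en-1-one, via bromo amino ketone 5 (not isolated)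
Conditions: NBS, THF, −78 °C; then 1 M HCl, 0 °C → rt
Reagents that add atoms: N-bromosuccinimide, O=C1CCC(=O)N1Br
Why: Electrophilic bromination of the silyl enol ether places bromine on C5, and acid then expels dimethylamine by β-elimination (the usual unveiling of such cycloadducts to enones), which should give the α-bromoenone without touching C8, C9 or the vinyl group.

Step 3
Reactants: 7 pent-1-en-3-one
Product: 9 2-(2-bromoethyl)-2-ethyl-1,3-dioxolane, via 1-bromopentan-3-one 8 (not isolated)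
Conditions: HBr (gas), CH2Cl2, 0 °C; then ethylene glycol, TsOH (cat.), rt
Reagents that add atoms: hydrogen bromide, Br; ethylene glycol, OCCO
Why: Conjugate hydrobromination of the enone followed by acid-catalysed ketalisation is the standard preparation of β-bromoethyl dioxolanes.

Step 4
Reactants: 6 (4R,5S)-2-bromo-4-ethenyl-4,5-dimethylcyclohex-2-en-1-one; 9 2-(2-bromoethyl)-2-ethyl-1,3-dioxolane
Product: 12 (4R,5S)-2,2-dibromo-3-[2-(2-ethyl-1,3-dioxolan-2-yl)ethyl]-4-ethenyl-4,5-dimethylcyclohexan-1-one (C3 epimers), via Grignard reagent 10 (not isolated), via bromo silyl enol ether 11 (not isolated)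
Conditions: 9, Mg, THF, 25 °C; then CuBr·SMe2 (20 mol%), Me3SiCl, 6, THF, −78 °C; then NBS, −78 → 0 °C
Reagents that add atoms: N-bromosuccinimide, O=C1CCC(=O)N1Br
Why: Copper-catalysed, Me3SiCl-accelerated conjugate addition of the ketal Grignard reagent to the α-bromoenone should join C1 to C10 (the C10 configuration is irrelevant), and NBS bromination of the resulting bromo silyl enol ether gives the geminal dibromide.

Step 5
Reactants: 12 (4R,5S)-2,2-dibromo-3-[2-(2-ethyl-1,3-dioxolan-2-yl)ethyl]-4-ethenyl-4,5-dimethylcyclohexan-1-one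
Product: 13 (4R,5S)-2-bromo-3-[2-(2-ethyl-1,3-dioxolan-2-yl)ethyl]-4-ethenyl-4,5-dimethylcyclohex-2-en-1-one
Conditions: DBU, toluene, 80 °C
Reagents that add atoms: none
Why: E2 dehydrobromination can only use the C10–H, so both C10 epimers should converge on the α-bromoenone that now carries the chain on C10.

Step 6
Reactants: 13 (4R,5S)-2-bromo-3-[2-(2-ethyl-1,3-dioxolan-2-yl)ethyl]-4-ethenyl-4,5-dimethylcyclohex-2-en-1-one
Product: 15 1-[(3S,5S,6R)-2-bromo-6-ethenyl-3-hydroxy-5,6-dimethylcyclohex-1-en-1-yl]pentan-3-one, via ketal alcohol 14 (not isolated)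
Conditions: (R)-2-methyl-CBS-oxazaborolidine (20 mol%), catecholborane, toluene, −78 °C; then MeOH; 1 M HCl, THF, rt
Reagents that add atoms: water, O
Why: In the Corey–Bakshi–Shibata reduction the bromoalkenyl flank acts as the large group, so the (R)-oxazaborolidine should set (6S) under reagent control while catecholborane leaves the vinyl group alone, and the acidic work-up hydrolyses the dioxolane.

Step 7
Reactants: 15 1-[(3S,5S,6R)-2-bromo-6-ethenyl-3-hydroxy-5,6-dimethylcyclohex-1-en-1-yl]pentan-3-one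
Product: 16 1-[(3S,5S,6R)-2-bromo-3-[(tert-butyldimethylsilyl)oxy]-6-ethenyl-5,6-dimethylcyclohex-1-en-1-yl]pentan-3-one
Conditions: TBSCl, imidazole, DMF, 40 °C
Reagents that add atoms: tert-butyldimethylsilyl chloride, C[Si](C)(Cl)C(C)(C)C
Why: Standard silylation of the secondary allylic alcohol installs the bulky group that later shields one face of ring A.

Step 8
Reactants: 16 1-[(3S,5S,6R)-2-bromo-3-[(tert-butyldimethylsilyl)oxy]-6-ethenyl-5,6-dimethylcyclohex-1-en-1-yl]pentan-3-one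
Product: 18 (1S,5R,6S,8S)-8-[(tert-butyldimethylsilyl)oxy]-5-ethenyl-1-(hydroxymethyl)-1,5,6-trimethyl-3,4,5,6,7,8-hexahydronaphthalen-2(1H)-one, via lithium dienolate 17 (not isolated)
Conditions: Pd2(dba)3 (5 mol%), P(tBu)3·HBF4 (12 mol%), LiN(SiMe3)2 (2.6 equiv), THF, 50 °C; then −78 °C, monomeric CH2O (THF solution from cracked paraformaldehyde); AcOH, −78 °C
Reagents that add atoms: formaldehyde, C=O
Why: Oxidative addition of zerovalent palladium into the C5–Br bond, displacement of bromide by the lithium enolate and C–C reductive elimination form C4–C5 (intramolecular palladium-catalysed ketone α-alkenylation is the closest known reaction type); the excess amide base then removes the doubly activated C4–H to give dienolate 17, which adds to formaldehyde at its α-carbon C4 (deconjugative aldol). Ring A closes as a six-membered ring in an enolendo mode through a seven-membered palladacycle, whereas the C2 enolate, which equilibrates through HN(SiMe3)2, could only give a cyclobutane. The one new stereocentre, quaternary C4, is controlled by the C6 silyl ether: in the planar dienolate the in-plane C18 methyl forces C6–H into the plane (allylic 1,3-strain), the OTBS group stands pseudoaxial on one face, and formaldehyde should enter from the other, placing C19 anti to O6 as in the target (4S). The step is stereoconvergent because both C4 epimers of the cyclised ketone and both enolate geometries funnel into the same dienolate. It needs C- over O-alkenylation (palladium eliminates from the C-bound enolate), α- over γ-attack of the dienolate (C10 is flanked by quaternary C9) and single hydroxymethylation (C4 is quaternary after one addition and the quench is cold). β-Elimination from the C5 vinylpalladium toward C6 cannot occur because it would give a cyclic allene.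

Step 9
Reactants: 19 3-(4-hydroxyphenyl)propanoic acid
Product: 21 3-(4-{[tri(propan-2-yl)silyl]oxy}phenyl)propanoic acid, via bis-silylated acid 20 (not isolated)
Conditions: iPr3SiCl (2.2 equiv), imidazole, DMF, rt; then K2CO3, MeOH/H2O, rt; 1 M HCl to pH 3
Reagents that add atoms: triisopropylsilyl chloride, CC(C)[Si](Cl)(C(C)C)C(C)C
Why: Silylation of both acidic OH groups followed by selective solvolysis of the labile silyl ester should leave the phenol as a base-stable silyl ether.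

Step 10
Reactants: 18 (1S,5R,6S,8S)-8-[(tert-butyldimethylsilyl)oxy]-5-ethenyl-1-(hydroxymethyl)-1,5,6-trimethyl-3,4,5,6,7,8-hexahydronaphthalen-2(1H)-one; 21 3-(4-{[tri(propan-2-yl)silyl]oxy}phenyl)propanoic acid
Product: 22 [(1S,5R,6S,8S)-8-[(tert-butyldimethylsilyl)oxy]-5-ethenyl-1,5,6-trimethyl-2-oxo-1,2,3,4,5,6,7,8-octahydronaphthalen-1-yl]methyl 3-(4-{[tri(propan-2-yl)silyl]oxy}phenyl)propanoate
Conditions: DCC, DMAP (cat.), CH2Cl2, 0 °C → rt
Reagents that add atoms: none
Why: Steglich esterification of the neopentyl primary alcohol is mild enough to avoid retro-aldol cleavage of the β-hydroxy ketone, and the ester then blocks that pathway for good.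

Step 11
Reactants: 22 [(1S,5R,6S,8S)-8-[(tert-butyldimethylsilyl)oxy]-5-ethenyl-1,5,6-trimethyl-2-oxo-1,2,3,4,5,6,7,8-octahydronaphthalen-1-yl]methyl 3-(4-{[tri(propan-2-yl)silyl]oxy}phenyl)propanoate; 23 4-bromofuran-2(5H)-one
Product: 25 [(1S,5R,6S,8S)-8-[(tert-butyldimethylsilyl)oxy]-1,5,6-trimethyl-2-oxo-5-[2-(5-oxo-2,5-dihydrofuran-3-yl)ethyl]-1,2,3,4,5,6,7,8-octahydronaphthalen-1-yl]methyl 3-(4-{[tri(propan-2-yl)silyl]oxy}phenyl)propanoate, via B-alkyl-9-BBN borane 24 (not isolated)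
Conditions: 9-BBN, THF, 0 °C → rt; then 23, PdCl2(dppf) (10 mol%), AsPh3, aq. K3PO4, DMF, rt
Reagents that add atoms: none
Why: Anti-Markovnikov hydroboration of the only unhindered alkene by 9-BBN (the tetrasubstituted C5=C10 alkene and the α-quaternary ketone should react far more slowly) and B-alkyl Suzuki–Miyaura coupling with the β-bromobutenolide join C12 to C13.

Step 12
Reactants: 25 [(1S,5R,6S,8S)-8-[(tert-butyldimethylsilyl)oxy]-1,5,6-trimethyl-2-oxo-5-[2-(5-oxo-2,5-dihydrofuran-3-yl)ethyl]-1,2,3,4,5,6,7,8-octahydronaphthalen-1-yl]methyl 3-(4-{[tri(propan-2-yl)silyl]oxy}phenyl)propanoate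
Product: 26 [(1S,5R,6S,8S)-8-hydroxy-1,5,6-trimethyl-2-oxo-5-[2-(5-oxo-2,5-dihydrofuran-3-yl)ethyl]-1,2,3,4,5,6,7,8-octahydronaphthalen-1-yl]methyl 3-(4-hydroxyphenyl)propanoate (target)
Conditions: Bu4NF, AcOH, THF, 0 °C → rt
Reagents that add atoms: none
Why: Fluoride-mediated desilylation of the aryl and the secondary silyl ether, buffered with acetic acid to spare the butenolide and the ester, should release the target.

Compound list
1 | (E)-2-methylbut-2-enal | C/C=C(\C)C=O | starting material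
2 | (E)-3-[(tert-butyldimethylsilyl)oxy]-N,N-dimethylbuta-1,3-dien-1-amine | CN(C)/C=C/C(=C)O[Si](C)(C)C(C)(C)C | starting material
3 | (1R,2S,6S)-4-[(tert-butyldimethylsilyl)oxy]-2-(dimethylamino)-1,6-dimethylcyclohex-3-ene-1-carbaldehyde (endo adduct) | C[C@H]1CC(O[Si](C)(C)C(C)(C)C)=C[C@H](N(C)C)[C@]1(C)C=O | intermediate
4 | (1S,5S,6R)-3-[(tert-butyldimethylsilyl)oxy]-6-ethenyl-N,N,5,6-tetramethylcyclohex-2-en-1-amine | C[C@H]1CC(O[Si](C)(C)C(C)(C)C)=C[C@H](N(C)C)[C@]1(C)C=C | intermediate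
5 | (3R,4R,5S)-2-bromo-3-(dimethylamino)-4-ethenyl-4,5-dimethylcyclohexan-1-one (C2 epimers) | C[C@H]1CC(=O)C(Br)[C@H](N(C)C)[C@]1(C)C=C | intermediate
6 | (4R,5S)-2-bromo-4-ethenyl-4,5-dimethylcyclohex-2-en-1-one | C[C@H]1CC(=O)C(Br)=C[C@]1(C)C=C | intermediate
7 | pent-1-en-3-one | C=CC(=O)CC | starting material
8 | 1-bromopentan-3-one | BrCCC(=O)CC | intermediate
9 | 2-(2-bromoethyl)-2-ethyl-1,3-dioxolane | BrCCC1(CC)OCCO1 | intermediate
10 | [2-(2-ethyl-1,3-dioxolan-2-yl)ethyl]magnesium bromide | Br[Mg]CCC1(CC)OCCO1 | intermediate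
11 | {[(4R,5S)-2-bromo-3-[2-(2-ethyl-1,3-dioxolan-2-yl)ethyl]-4-ethenyl-4,5-dimethylcyclohex-1-en-1-yl]oxy}trimethylsilane (C3 epimers) | C[C@H]1CC(O[Si](C)(C)C)=C(Br)C(CCC2(CC)OCCO2)[C@]1(C)C=C | intermediate
12 | (4R,5S)-2,2-dibromo-3-[2-(2-ethyl-1,3-dioxolan-2-yl)ethyl]-4-ethenyl-4,5-dimethylcyclohexan-1-one (C3 epimers) | C[C@H]1CC(=O)C(Br)(Br)C(CCC2(CC)OCCO2)[C@]1(C)C=C | intermediate
13 | (4R,5S)-2-bromo-3-[2-(2-ethyl-1,3-dioxolan-2-yl)ethyl]-4-ethenyl-4,5-dimethylcyclohex-2-en-1-one | C[C@H]1CC(=O)C(Br)=C(CCC2(CC)OCCO2)[C@]1(C)C=C | intermediate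
14 | (1S,4R,5S)-2-bromo-3-[2-(2-ethyl-1,3-dioxolan-2-yl)ethyl]-4-ethenyl-4,5-dimethylcyclohex-2-en-1-ol | C[C@H]1C[C@H](O)C(Br)=C(CCC2(CC)OCCO2)[C@]1(C)C=C | intermediate
15 | 1-[(3S,5S,6R)-2-bromo-6-ethenyl-3-hydroxy-5,6-dimethylcyclohex-1-en-1-yl]pentan-3-one | C[C@H]1C[C@H](O)C(Br)=C(CCC(=O)CC)[C@]1(C)C=C | intermediate
16 | 1-[(3S,5S,6R)-2-bromo-3-[(tert-butyldimethylsilyl)oxy]-6-ethenyl-5,6-dimethylcyclohex-1-en-1-yl]pentan-3-one | C[C@H]1C[C@H](O[Si](C)(C)C(C)(C)C)C(Br)=C(CCC(=O)CC)[C@]1(C)C=C | intermediate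
17 | lithium (5R,6S,8S)-8-[(tert-butyldimethylsilyl)oxy]-5-ethenyl-1,5,6-trimethyl-3,4,5,6,7,8-hexahydronaphthalen-2-olate | C[C@H]1C[C@H](O[Si](C)(C)C(C)(C)C)C2=C(CCC([O-])=C2C)[C@]1(C)C=C.[Li+] | intermediate
18 | (1S,5R,6S,8S)-8-[(tert-butyldimethylsilyl)oxy]-5-ethenyl-1-(hydroxymethyl)-1,5,6-trimethyl-3,4,5,6,7,8-hexahydronaphthalen-2(1H)-one | C[C@H]1C[C@H](O[Si](C)(C)C(C)(C)C)C2=C(CCC(=O)[C@]2(C)CO)[C@]1(C)C=C | intermediate
19 | 3-(4-hydroxyphenyl)propanoic acid | OC(=O)CCc1ccc(O)cc1 | starting material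
20 | tri(propan-2-yl)silyl 3-(4-{[tri(propan-2-yl)silyl]oxy}phenyl)propanoate | CC(C)[Si](C(C)C)(C(C)C)OC(=O)CCc1ccc(O[Si](C(C)C)(C(C)C)C(C)C)cc1 | intermediate
21 | 3-(4-{[tri(propan-2-yl)silyl]oxy}phenyl)propanoic acid | OC(=O)CCc1ccc(O[Si](C(C)C)(C(C)C)C(C)C)cc1 | intermediate
22 | [(1S,5R,6S,8S)-8-[(tert-butyldimethylsilyl)oxy]-5-ethenyl-1,5,6-trimethyl-2-oxo-1,2,3,4,5,6,7,8-octahydronaphthalen-1-yl]methyl 3-(4-{[tri(propan-2-yl)silyl]oxy}phenyl)propanoate | C[C@H]1C[C@H](O[Si](C)(C)C(C)(C)C)C2=C(CCC(=O)[C@]2(C)COC(=O)CCc2ccc(O[Si](C(C)C)(C(C)C)C(C)C)cc2)[C@]1(C)C=C | intermediate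
23 | 4-bromofuran-2(5H)-one | BrC1=CC(=O)OC1 | starting material
24 | B-alkyl-9-borabicyclo[3.3.1]nonane formed from 22 at C12 | C[C@H]1C[C@H](O[Si](C)(C)C(C)(C)C)C2=C(CCC(=O)[C@]2(C)COC(=O)CCc2ccc(O[Si](C(C)C)(C(C)C)C(C)C)cc2)[C@]1(C)CCB1C2CCCC1CCC2 | intermediate
25 | [(1S,5R,6S,8S)-8-[(tert-butyldimethylsilyl)oxy]-1,5,6-trimethyl-2-oxo-5-[2-(5-oxo-2,5-dihydrofuran-3-yl)ethyl]-1,2,3,4,5,6,7,8-octahydronaphthalen-1-yl]methyl 3-(4-{[tri(propan-2-yl)silyl]oxy}phenyl)propanoate | C[C@H]1C[C@H](O[Si](C)(C)C(C)(C)C)C2=C(CCC(=O)[C@]2(C)COC(=O)CCc2ccc(O[Si](C(C)C)(C(C)C)C(C)C)cc2)[C@]1(C)CCC1=CC(=O)OC1 | intermediate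
26 | [(1S,5R,6S,8S)-8-hydroxy-1,5,6-trimethyl-2-oxo-5-[2-(5-oxo-2,5-dihydrofuran-3-yl)ethyl]-1,2,3,4,5,6,7,8-octahydronaphthalen-1-yl]methyl 3-(4-hydroxyphenyl)propanoate | C[C@H]1C[C@H](O)C2=C(CCC(=O)[C@]2(C)COC(=O)CCc2ccc(O)cc2)[C@]1(C)CCC1=CC(=O)OC1 | target

Total step count: 12. Longest linear sequence: 10 steps (steps 1, 2, 4, 5, 6, 7, 8, 10, 11, 12); steps 3 and 9 prepare side fragments.

Steps most likely to fail

Step 8. Oxidative addition and C–C reductive elimination at the fully substituted C5 may be outrun by protodebromination or O-alkenylation. The dienolate may also be lost by proton shuffling to an isomeric dienolate or by retro-aldol cleavage during hydroxymethylation in the same flask. Fallback: setting out from 16, the bond is formed without a transition metal by photostimulated SRN1 substitution (KOtBu, liquid NH3/THF, hν, −33 °C; NH4Cl quench). This should give the cyclised β,γ-unsaturated ketone (5R,6S,8S)-8-[(tert-butyldimethylsilyl)oxy]-5-ethenyl-1,5,6-trimethyl-3,4,5,6,7,8-hexahydronaphthalen-2(1H)-one F1 as a C4 epimer mixture. In a separate operation F1 is deprotonated with LiN(SiMe3)2 at −78 °C to dienolate 17 and treated with formaldehyde, coming back to the route at 18.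

Step 4. The organocopper reagent may attack the α-bromoenone by halogen–metal exchange, reductive debromination or 1,2-addition instead of conjugate addition. Fallback: setting out from 4, 1 M HCl in THF should unveil the parent enone (4R,5S)-4-ethenyl-4,5-dimethylcyclohex-2-en-1-one F2. The same copper-catalysed addition of 10 with Me3SiCl gives the silyl enol ether {[(4R,5S)-3-[2-(2-ethyl-1,3-dioxolan-2-yl)ethyl]-4-ethenyl-4,5-dimethylcyclohex-1-en-1-yl]oxy}trimethylsilane F3. NBS converts F3 in the flask into the monobromo ketone (4R,5S)-2-bromo-3-[2-(2-ethyl-1,3-dioxolan-2-yl)ethyl]-4-ethenyl-4,5-dimethylcyclohexan-1-one F4. LiN(SiMe3)2 and Me3SiCl then turn F4 into the bromo silyl enol ether 11, where the route is rejoined.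

Step 1. With a β-substituted enal the hydrogen-bond-catalysed cycloaddition may be slow, so that an uncatalysed background reaction erodes facial selectivity. Fallback: auxiliary control, setting out from 1. 4-Methoxybut-3-en-2-one and (2S,5S)-2,5-diphenylpyrrolidine condense to the vinylogous amide (E)-4-[(2S,5S)-2,5-diphenylpyrrolidin-1-yl]but-3-en-2-one F5. KN(SiMe3)2 and TBSCl give the chiral diene (2S,5S)-1-[(1E)-3-[(tert-butyldimethylsilyl)oxy]buta-1,3-dien-1-yl]-2,5-diphenylpyrrolidine F6. Thermal cycloaddition with 1 gives the aldehyde (1R,2S,6S)-4-[(tert-butyldimethylsilyl)oxy]-2-[(2S,5S)-2,5-diphenylpyrrolidin-1-yl]-1,6-dimethylcyclohex-3-ene-1-carbaldehyde F7. Wittig methylenation gives the vinyl compound (2S,5S)-1-[(1S,5S,6R)-3-[(tert-butyldimethylsilyl)oxy]-6-ethenyl-5,6-dimethylcyclohex-2-en-1-yl]-2,5-diphenylpyrrolidine F8. NBS followed by aqueous acid, as in step 2, comes back to the route at 6 with release of the pyrrolidine; the auxiliary enantiomer that gives the sense shown would be used.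

Further compounds
F1 | step 8 | (5R,6S,8S)-8-[(tert-butyldimethylsilyl)oxy]-5-ethenyl-1,5,6-trimethyl-3,4,5,6,7,8-hexahydronaphthalen-2(1H)-one (C1 epimers) | C[C@H]1C[C@H](O[Si](C)(C)C(C)(C)C)C2=C(CCC(=O)C2C)[C@]1(C)C=C
F2 | step 4 | (4R,5S)-4-ethenyl-4,5-dimethylcyclohex-2-en-1-one | C[C@H]1CC(=O)C=C[C@]1(C)C=C
F3 | step 4 | {[(4R,5S)-3-[2-(2-ethyl-1,3-dioxolan-2-yl)ethyl]-4-ethenyl-4,5-dimethylcyclohex-1-en-1-yl]oxy}trimethylsilane (C3 epimers) | C[C@H]1CC(O[Si](C)(C)C)=CC(CCC2(CC)OCCO2)[C@]1(C)C=C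
F4 | step 4 | (4R,5S)-2-bromo-3-[2-(2-ethyl-1,3-dioxolan-2-yl)ethyl]-4-ethenyl-4,5-dimethylcyclohexan-1-one (C2 and C3 epimers) | C[C@H]1CC(=O)C(Br)C(CCC2(CC)OCCO2)[C@]1(C)C=C
F5 | step 1 | (E)-4-[(2S,5S)-2,5-diphenylpyrrolidin-1-yl]but-3-en-2-one | CC(=O)/C=C/N1[C@H](c2ccccc2)CC[C@H]1c1ccccc1
F6 | step 1 | (2S,5S)-1-[(1E)-3-[(tert-butyldimethylsilyl)oxy]buta-1,3-dien-1-yl]-2,5-diphenylpyrrolidine | C=C(O[Si](C)(C)C(C)(C)C)/C=C/N1[C@H](c2ccccc2)CC[C@H]1c1ccccc1
F7 | step 1 | (1R,2S,6S)-4-[(tert-butyldimethylsilyl)oxy]-2-[(2S,5S)-2,5-diphenylpyrrolidin-1-yl]-1,6-dimethylcyclohex-3-ene-1-carbaldehyde | C[C@H]1CC(O[Si](C)(C)C(C)(C)C)=C[C@H](N2[C@H](c3ccccc3)CC[C@H]2c2ccccc2)[C@]1(C)C=O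
F8 | step 1 | (2S,5S)-1-[(1S,5S,6R)-3-[(tert-butyldimethylsilyl)oxy]-6-ethenyl-5,6-dimethylcyclohex-2-en-1-yl]-2,5-diphenylpyrrolidine | C[C@H]1CC(O[Si](C)(C)C(C)(C)C)=C[C@H](N2[C@H](c3ccccc3)CC[C@H]2c2ccccc2)[C@]1(C)C=C
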